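Eudesmane numbering is used: ring A = C1–C5 and C10, ring B = C5–C10, C14 on C10, C15 on C4, and C11–C13 form the isopropylidene group.
Retrosynthetic cuts, in order: the C3–O ester bond; both C–O bonds of the cis C3/C4 diol (back to a C3=C4 alkene); C7=C11 (an acetone unit); C4–C15 (back to a C4 ketone); last, C5–C6 and C9–C10 together.
Enabling feature: with C4 as a ketone, ring A is 3-methylcyclohex-2-enone, so C5=C10 is a 2π unit with C10 electrophilic. With the C8 oxygen as a silyl enol ether, C6–C7–C8–C9 is a 2-silyloxybutadiene with C9 nucleophilic, so the [4+2] union is polarity matched (para orientation).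
Forward order: ring A is bought and ring B arises in the cycloaddition. This step also leaves C8 masked as a C7=C8 enol silane, which tells the two carbonyls apart and fixes the site of the later C7–C11 bond. C15, C11–C13, the diol and the ester then follow.
Stereochemistry: C10 comes from the chiral counteranion of the cycloaddition catalyst, C5 from equilibration through the C4 ketone, C3 and C4 from OsO4 attack anti to the axial C10 methyl, and the side-chain centre from (S)-1-bromo-2-methylbutane.

Key step: step 2

Assumption: the (S,S) antipode of the catalyst is taken to leave the Si face at C10 of the enone open; should the opposite sense be found, the mirror-image catalyst is used and nothing else changes.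

Step 1
Reactants: 1 but-3-en-2-one
Product: 2 2-[(tert-butyldimethylsilyl)oxy]buta-1,3-diene
Conditions: TBSOTf, Et3N, Et2O, 0 °C
Reagents that add atoms: tert-butyldimethylsilyl trifluoromethanesulfonate CC(C)(C)[Si](C)(C)OS(=O)(=O)C(F)(F)F
Why: Soft enolisation (silyl triflate/amine silyl enol ether formation) takes the only enolisable position, the CH3 group, and gives the cross-conjugated 2-silyloxydiene without forming a stereocentre.

Step 2
Reactants: 2 2-[(tert-butyldimethylsilyl)oxy]buta-1,3-diene; 3 3-methylcyclohex-2-en-1-one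
Product: 4 cis adduct (4aR,8aS)-6-[(tert-butyldimethylsilyl)oxy]-4a-methyl-3,4,4a,5,8,8a-hexahydronaphthalen-1(2H)-one (10β-CH3 and 5β-H)
Conditions: (S,S)-IDPi (BINOL-derived imidodiphosphorimidate Brønsted acid, N-triflyl, bulky 3,3'-aryl groups, 5 mol %), 2 (2 equiv), PhMe, −40 → −20 °C; Et3N quench
Reagents that add atoms: none
Why: Proposed new method: the acid protodesilylates a trace of 2 to the ion pair TBS+ IDPi−, this silylium ion binds the C4 carbonyl oxygen of 3, the nucleophilic terminus C9 of the diene attacks the cationic C10 and C5 closes onto C6 in a strongly asynchronous [4+2] cycloaddition (double Mukaiyama–Michael limit), after which the silylium ion on the C4 oxygen passes to the next molecule of 3 while the C8–OTBS group stays as the C7=C8 enol silane. The closest known reaction types are the achiral triflimide- or AlBr3/AlMe3-promoted Diels–Alder reactions of hindered 2-silyloxydienes with β,β-disubstituted enones and the silylium–IDPi catalysed asymmetric Diels–Alder and Mukaiyama–Michael reactions of simple α,β-unsaturated esters, and what is new is enantiocontrol on a β-methyl cyclic enone. Ring B closes as a suprafacial [4π+2π] addition across C5=C10 (in the stepwise limit a 6-(enolexo)-endo-trig Michael closure), so C9 and C6 arrive on one face and the ring fusion is cis. C10 is controlled by the confined chiral anion, which has to leave open the Si face at C10 (the α face), and C5 (5β-H) follows from the suprafacial course and is corrected in step 3. The step needs para regiochemistry, 1,4- over 1,2-attack and a single addition: the first is secured by the matched polarisation (largest diene HOMO coefficient at C9, largest LUMO coefficient of the O-silylated enone at C10), the second by the bulky silyl group on the carbonyl oxygen, the third by the lower nucleophilicity of the trisubstituted enol silane of 4 compared with the terminal CH2 of 2.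

Step 3
Reactants: 4 cis adduct
Product: 5 trans ketone (4aR,8aR)-6-[(tert-butyldimethylsilyl)oxy]-4a-methyl-3,4,4a,5,8,8a-hexahydronaphthalen-1(2H)-one (10β-CH3 and 5α-H)
Conditions: DBU (0.5 equiv), PhMe, 80 °C
Reagents that add atoms: none
Why: Base-mediated epimerisation through the C4/C5 enolate (thermodynamic equilibration of a cis- to a trans-1-decalone) inverts only C5, the sole stereocentre α to the ketone, and should favour the trans isomer, in which the sp2 atoms C4 and C8 remove two of the syn-axial contacts of the C10 methyl, while recovered 4 can be resubmitted.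

Step 4
Reactants: 5 trans ketone
Product: 7 enol triflate (4aR,8aR)-6-[(tert-butyldimethylsilyl)oxy]-4a-methyl-3,4,4a,5,8,8a-hexahydronaphthalen-1-yl trifluoromethanesulfonate, via potassium enolate 6 (not isolated)
Conditions: KN(SiMe3)2, THF, −78 °C; then PhNTf2, −78 → 0 °C
Reagents that add atoms: N-phenylbis(trifluoromethanesulfonimide) O=S(=O)(N(c1ccccc1)S(=O)(=O)C(F)(F)F)C(F)(F)F; potassium bis(trimethylsilyl)amide C[Si](C)(C)[N-][Si](C)(C)C.[K+] (potassium of 6)
Why: Kinetic deprotonation by the bulky amide takes the open C3 methylene rather than the tertiary ring-fusion C5–H, and O-sulfonylation of the enolate (enol triflate formation) fixes the double bond at C3=C4 without touching C5 or the TBS enol ether.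

Step 5
Reactants: 7 enol triflate
Product: 8 tert-butyl{[(4aR,8aR)-5,8a-dimethyl-1,4,4a,7,8,8a-hexahydronaphthalen-2-yl]oxy}dimethylsilane
Conditions: MeMgBr, Fe(acac)3 (5 mol %), THF/NMP, −30 → 0 °C
Reagents that add atoms: methylmagnesium bromide C[Mg]Br
Why: Iron-catalysed Kumada-type cross-coupling of an alkenyl triflate replaces C4–OTf by C4–CH3 (C15) with the double bond held at C3=C4, and the TBS enol ether is inert to the Grignard reagent at this temperature.

Step 6
Reactants: 8 methyl diene
Product: 9 (3R,4aR,8aR)-3-(2-methoxypropan-2-yl)-5,8a-dimethyl-3,4,4a,7,8,8a-hexahydronaphthalen-2(1H)-one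
Conditions: Me2C(OMe)2, TMSOTf (10 mol %), 2,6-di-tert-butyl-4-methylpyridine (5 mol %), CH2Cl2, −78 °C
Reagents that add atoms: 2,2-dimethoxypropane COC(C)(C)OC
Why: Mukaiyama aldol-type addition of the regiodefined C7=C8 enol silane to the oxocarbenium ion of the ketal forms C7–C11 at C7 only, the isolated C3=C4 alkene being far less nucleophilic, and the new C7 centre (drawn as the equatorial 7β epimer) is erased in step 7, so either epimer serves.

Step 7
Reactants: 9 β-methoxy ketone
Product: 10 (4aR,8aR)-5,8a-dimethyl-3-(propan-2-ylidene)-3,4,4a,7,8,8a-hexahydronaphthalen-2(1H)-one (eudesma-3,7(11)-dien-8-one)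
Conditions: KOt-Bu (20 mol %), THF, 0 °C → rt
Reagents that add atoms: none
Why: E1cB elimination of methoxide from the β-methoxy ketone gives the conjugated tetrasubstituted C7=C11 enone, an ether having no retro-aldol path, and C5 and C10 carry no acidic hydrogen.

Step 8
Reactants: 10 dienone
Product: 11 diol (4aR,5S,6R,8aR)-5,6-dihydroxy-5,8a-dimethyl-3-(propan-2-ylidene)octahydronaphthalen-2(1H)-one (3α,4α-diol)
Conditions: OsO4 (2 mol %), NMO, acetone/H2O, 0 °C → rt
Reagents that add atoms: osmium tetroxide O=[Os](=O)(=O)=O; N-methylmorpholine N-oxide C[N+]1([O-])CCOCC1; water O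
Why: In the Upjohn dihydroxylation OsO4 adds suprafacially to the electron-rich trisubstituted C3=C4 alkene rather than to the electron-poor tetrasubstituted C7=C11 enone, and from the α face opposite the axial C10 methyl, which sets C3 (R, axial OH) and C4 (S, equatorial OH, axial CH3) as the cis diol.

Step 9
Reactants: 12 (S)-1-bromo-2-methylbutane
Product: 14 (S)-3-methylpentanoic acid, via Grignard reagent 13 (not isolated)
Conditions: Mg, THF, reflux; CO2, −20 °C; aq HCl
Reagents that add atoms: magnesium [Mg] (magnesium of 13); carbon dioxide O=C=O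
Why: Grignard formation and carboxylation lengthen the chain by one carbon, and the stereocentre, one carbon away from the metal-bearing carbon, takes no part and keeps its configuration.

Step 10
Reactants: 11 diol; 14 (S)-3-methylpentanoic acid
Product: 15 target (1S,2R,4aR,8aR)-1-hydroxy-1,4a-dimethyl-6-oxo-7-(propan-2-ylidene)decahydronaphthalen-2-yl (3S)-3-methylpentanoate
Conditions: DCC, DMAP (20 mol %), CH2Cl2, 0 °C → rt
Reagents that add atoms: none
Why: Steglich esterification acylates the secondary C3 hydroxyl while the tertiary C4 hydroxyl is too hindered to react, and no stereocentre is touched.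

Compound list
1 | but-3-en-2-one | C=CC(C)=O | starting material
2 | 2-[(tert-butyldimethylsilyl)oxy]buta-1,3-diene | C=CC(=C)O[Si](C)(C)C(C)(C)C | intermediate
3 | 3-methylcyclohex-2-en-1-one | CC1=CC(=O)CCC1 | starting material
4 | cis adduct, (4aR,8aS)-6-[(tert-butyldimethylsilyl)oxy]-4a-methyl-3,4,4a,5,8,8a-hexahydronaphthalen-1(2H)-one | O=C1CCC[C@]2(C)CC(O[Si](C)(C)C(C)(C)C)=CC[C@H]12 | intermediate
5 | trans ketone, (4aR,8aR)-6-[(tert-butyldimethylsilyl)oxy]-4a-methyl-3,4,4a,5,8,8a-hexahydronaphthalen-1(2H)-one | O=C1CCC[C@]2(C)CC(O[Si](C)(C)C(C)(C)C)=CC[C@@H]12 | intermediate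
6 | potassium C3=C4 enolate of 5 | [K+].[O-]C1=CCC[C@]2(C)CC(O[Si](C)(C)C(C)(C)C)=CC[C@@H]12 | intermediate
7 | enol triflate, (4aR,8aR)-6-[(tert-butyldimethylsilyl)oxy]-4a-methyl-3,4,4a,5,8,8a-hexahydronaphthalen-1-yl trifluoromethanesulfonate | O=S(=O)(OC1=CCC[C@]2(C)CC(O[Si](C)(C)C(C)(C)C)=CC[C@@H]12)C(F)(F)F | intermediate
8 | tert-butyl{[(4aR,8aR)-5,8a-dimethyl-1,4,4a,7,8,8a-hexahydronaphthalen-2-yl]oxy}dimethylsilane | CC1=CCC[C@]2(C)CC(O[Si](C)(C)C(C)(C)C)=CC[C@@H]12 | intermediate
9 | (3R,4aR,8aR)-3-(2-methoxypropan-2-yl)-5,8a-dimethyl-3,4,4a,7,8,8a-hexahydronaphthalen-2(1H)-one | CC1=CCC[C@]2(C)CC(=O)[C@@H](C(C)(C)OC)C[C@@H]12 | intermediate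
10 | (4aR,8aR)-5,8a-dimethyl-3-(propan-2-ylidene)-3,4,4a,7,8,8a-hexahydronaphthalen-2(1H)-one | CC1=CCC[C@]2(C)CC(=O)C(=C(C)C)C[C@@H]12 | intermediate
11 | (4aR,5S,6R,8aR)-5,6-dihydroxy-5,8a-dimethyl-3-(propan-2-ylidene)octahydronaphthalen-2(1H)-one | O[C@@H]1CC[C@]2(C)CC(=O)C(=C(C)C)C[C@H]2[C@]1(C)O | intermediate
12 | (S)-1-bromo-2-methylbutane | CC[C@H](C)CBr | starting material
13 | (S)-2-methylbutylmagnesium bromide | CC[C@H](C)C[Mg]Br | intermediate
14 | (S)-3-methylpentanoic acid | CC[C@H](C)CC(=O)O | intermediate
15 | (1S,2R,4aR,8aR)-1-hydroxy-1,4a-dimethyl-6-oxo-7-(propan-2-ylidene)decahydronaphthalen-2-yl (3S)-3-methylpentanoate | CC[C@H](C)CC(=O)O[C@@H]1CC[C@]2(C)CC(=O)C(=C(C)C)C[C@H]2[C@]1(C)O | target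

Total step count: 10. Longest linear sequence: 9 (steps 1 to 8 and step 10).

Steps most likely to fail

Step 2. Three things may go wrong:
- Turnover may stall because the β,β-disubstituted C10 is hard to reach inside the confined ion pair.
- The diene may be lost to protodesilylation or oligomerisation.
- The anion may tell the two faces of the flat enone apart poorly.

The fallback sets out from 2 and 3 and returns at 11.
- The cycloaddition is run with the achiral mixed Lewis acid AlBr3/AlMe3 (PhMe/CH2Cl2, low temperature). This is a known promoter for hindered 2-silyloxydiene and β,β-disubstituted enone pairs, and it gives 4 together with its mirror image, ent-cis adduct F1.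
- Steps 3 to 8 are then run unchanged on the racemate. They carry along ent-trans ketone F2, ent-potassium enolate F3, ent-enol triflate F4, ent-methyl diene F5, ent-methoxy ketone F6, ent-dienone F7 and ent-diol F8.
- The racemic diol is esterified at the C3 hydroxyl with (S)-O-methylmandelic acid (DCC, DMAP). This gives the mandelate of 11 F9 and the mandelate of the ent-diol F10, which are diastereomers and are separated by chromatography or crystallisation.
- Methanolysis of F9 (K2CO3, MeOH) returns enantiopure 11.

Step 3. The cis/trans equilibrium may lie less far on the trans side than hoped, because the sp2 atoms of both rings level the strain difference. Slow loss of the enol silane may also compete on long heating.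

The fallback replaces thermodynamic control by kinetic protonation. It sets out from 4 and returns at 5.
- Thermodynamic silylation (Me3SiCl, Et3N, DMF, 80 °C) gives the tetrasubstituted C4=C5 trimethylsilyl enol ether F11.
- MeLi (THF, 0 °C) cleaves only the trimethylsilyl group and gives the lithium C4=C5 enolate F12.
- Protonation at −78 °C with a hindered phenol should occur at C5 from the α face, anti to the adjacent C10 methyl, and so give 5.

Step 6. The hindered tertiary oxocarbenium ion may react too slowly with the TBS enol ether, so that protodesilylation or acid-induced migration of the C3=C4 double bond takes over.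

The fallback avoids acid and carbonyl addition altogether. It sets out from 8 and returns at 10.
- Bu4NF/AcOH (THF) frees the C8 ketone F13.
- Kinetic deprotonation at C7 follows (LiN(i-Pr)2, THF, −78 °C; C9 is neopentyl). CS2, LiN(SiMe3)2 and MeI then give the α-oxoketene dithioacetal F14.
- Excess Me2CuLi (Et2O, −78 → 0 °C) exchanges both methylthio groups for methyl by conjugate addition–elimination and gives 10.

Further compounds
F1 | step 2 | ent-cis adduct (mirror image of 4) | O=C1CCC[C@@]2(C)CC(O[Si](C)(C)C(C)(C)C)=CC[C@@H]12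
F2 | step 2 | ent-trans ketone (mirror image of 5) | O=C1CCC[C@@]2(C)CC(O[Si](C)(C)C(C)(C)C)=CC[C@H]12
F3 | step 2 | ent-potassium enolate (mirror image of 6) | [K+].[O-]C1=CCC[C@@]2(C)CC(O[Si](C)(C)C(C)(C)C)=CC[C@H]12
F4 | step 2 | ent-enol triflate (mirror image of 7) | O=S(=O)(OC1=CCC[C@@]2(C)CC(O[Si](C)(C)C(C)(C)C)=CC[C@H]12)C(F)(F)F
F5 | step 2 | ent-methyl diene (mirror image of 8) | CC1=CCC[C@@]2(C)CC(O[Si](C)(C)C(C)(C)C)=CC[C@H]12
F6 | step 2 | ent-methoxy ketone (mirror image of 9) | CC1=CCC[C@@]2(C)CC(=O)[C@H](C(C)(C)OC)C[C@H]12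
F7 | step 2 | ent-dienone (mirror image of 10) | CC1=CCC[C@@]2(C)CC(=O)C(=C(C)C)C[C@H]12
F8 | step 2 | ent-diol (mirror image of 11) | O[C@H]1CC[C@@]2(C)CC(=O)C(=C(C)C)C[C@@H]2[C@@]1(C)O
F9 | step 2 | mandelate of 11, C3 (S)-2-methoxy-2-phenylacetate | CO[C@H](C(=O)O[C@@H]1CC[C@]2(C)CC(=O)C(=C(C)C)C[C@H]2[C@]1(C)O)c3ccccc3
F10 | step 2 | mandelate of the ent-diol, C3 (S)-2-methoxy-2-phenylacetate | CO[C@H](C(=O)O[C@H]1CC[C@@]2(C)CC(=O)C(=C(C)C)C[C@@H]2[C@@]1(C)O)c3ccccc3
F11 | step 3 | C4=C5 trimethylsilyl enol ether | C[Si](C)(C)OC1=C2CC=C(O[Si](C)(C)C(C)(C)C)C[C@@]2(C)CCC1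
F12 | step 3 | lithium C4=C5 enolate | [Li+].[O-]C1=C2CC=C(O[Si](C)(C)C(C)(C)C)C[C@@]2(C)CCC1
F13 | step 6 | C8 ketone, (4aR,8aR)-5,8a-dimethyl-3,4,4a,7,8,8a-hexahydronaphthalen-2(1H)-one | CC1=CCC[C@]2(C)CC(=O)CC[C@@H]12
F14 | step 6 | α-oxoketene dithioacetal, (4aR,8aR)-3-[bis(methylsulfanyl)methylidene]-5,8a-dimethyl-3,4,4a,7,8,8a-hexahydronaphthalen-2(1H)-one | CC1=CCC[C@]2(C)CC(=O)C(=C(SC)SC)C[C@@H]12
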